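**Retrosynthetic overview**
1. Target 11 is the hydrogen malonate of ent-copalol (5R,9R,10R, labdane numbering); the ester C–O bond is cut to give ent-copalol 9 and Meldrum's acid 10.
2. 9 comes from enoate 8, which comes from methyl ketone 6 and phosphonate 7 (Horner–Wadsworth–Emmons builds C13=C14, then DIBAL-H).
3. 6 comes from hydroxy ketone 4; the C8 oxygen is removed towards the C17 methyl to give the exocyclic 8(17)-alkene.
4. 4 comes from enol ether 3, which comes from acyclic (5E,9E)-farnesylacetone 1 in one asymmetric proton-initiated cascade that ends with the key C8–O bond.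
5. Ring order: ring A (C4–C5), ring B (C9–C10), then a temporary dihydropyran (C8–O) that is opened again in steps 1 and 2.

Assumption: the all-E isomer of farnesylacetone is used (bought as such or separated from the commercial isomer mixture), and of the two catalyst antipodes (from (R)- or (S)-BINOL) the one found by screening to give the 5R,9R,10R series is used.

**Step 1**
Reactants: 1 (5E,9E)-farnesylacetone
Product: 4 ent-8α-hydroxy-14,15-dinorlabdan-13-one (hydroxy ketone), via oxocarbenium ion 2 (not isolated), via ent-sclareol oxide 3 (not isolated)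
Conditions: confined chiral IDPi Brønsted acid (3 mol %), (CF3)3COH, −10 °C; then THF, 0.5 M aq HCl, 23 °C; recrystallise
Reagents that add atoms: water, O
Why: Proposed new method: a confined chiral imidodiphosphorimidate acid in a fluorinated alcohol protonates the terminal alkene of 1 held in a chair–chair fold, the two E-alkenes add anti in sequence (C4–C5, then C9–C10) so that the catalyst pocket and the alkene geometry set C5, C9 and C10 of the trans-decalin, and the ketone oxygen captures the C8 cation to form the key C8–O bond, giving oxocarbenium 2, which loses a proton to enol ether 3 that dilute acid hydrolyses to crystalline 4; the closest known reaction types are the IDPi-catalysed asymmetric cyclization of homofarnesol to ambrox (hydroxyl termination) and the racemic superacid or enzymatic cyclization of farnesylacetone to sclareol oxide, whereas carbonyl-oxygen termination under asymmetric Brønsted acid catalysis has not been shown.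

**Step 2**
Reactants: 4 ent-8α-hydroxy-14,15-dinorlabdan-13-one
Product: 6 ent-14,15-dinorlabd-8(17)-en-13-one, via chlorosulfite ester 5 (not isolated)
Conditions: SOCl2, pyridine, CH2Cl2, −78 °C
Reagents that add atoms: none
Why: E2 dehydration through the chlorosulfite: the equatorial C8–O bond has no antiperiplanar ring hydrogen, so pyridine takes a proton from the freely rotating axial C17 methyl and the exocyclic 8(17)-alkene forms, with C5, C9 and C10 untouched.

**Step 3**
Reactants: 6 ent-14,15-dinorlabd-8(17)-en-13-one; 7 triethyl phosphonoacetate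
Product: 8 ethyl ent-copalate (13E)
Conditions: NaH, THF, 0 → 60 °C; chromatography (AgNO3–SiO2) to remove the 13Z isomer
Reagents that add atoms: triethyl phosphonoacetate (7), CCOC(=O)CP(=O)(OCC)OCC
Why: Horner–Wadsworth–Emmons olefination of the methyl ketone places the larger C12 chain trans to the ester (E, expected about 4–5:1), and the minor Z isomer is separated.

**Step 4**
Reactants: 8 ethyl ent-copalate
Product: 9 ent-copalol
Conditions: DIBAL-H, CH2Cl2, −78 °C; Rochelle salt
Reagents that add atoms: none
Why: 1,2-reduction of the α,β-unsaturated ester with DIBAL-H gives the E-allylic alcohol and leaves both alkenes and all stereocentres unchanged.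

**Step 5**
Reactants: 9 ent-copalol; 10 Meldrum's acid
Product: 11 target, 3-{[(2E)-3-methyl-5-[(1R,4aR,8aR)-5,5,8a-trimethyl-2-methylidenedecahydronaphthalen-1-yl]pent-2-en-1-yl]oxy}-3-oxopropanoic acid
Conditions: toluene, 85 °C
Reagents that add atoms: Meldrum's acid (10), CC1(C)OC(=O)CC(=O)O1
Why: ring-opening alcoholysis (O-acylation) of Meldrum's acid by the primary allylic alcohol forms the ester C–O bond and releases acetone, giving the malonic half-ester directly without protecting groups or strong acid that could move the exocyclic alkene.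

**Compound list**
1 | (5E,9E)-farnesylacetone, (5E,9E)-6,10,14-trimethylpentadeca-5,9,13-trien-2-one | CC(=O)CC/C=C(\C)CC/C=C(\C)CCC=C(C)C | starting material
2 | tricyclic oxocarbenium ion (C8–O+=C13; 5R,8S,9S,10R; ion pair with the catalyst anion) | C[C@@]12CCCC(C)(C)[C@H]1CC[C@@]3(C)[C@H]2CCC(C)=[O+]3 | intermediate
3 | ent-sclareol oxide (ent-8α,13-epoxy-14,15-dinorlabd-12-ene; 5R,8S,9S,10R) | C[C@@]12CCCC(C)(C)[C@H]1CC[C@@]3(C)[C@H]2CC=C(C)O3 | intermediate
4 | ent-8α-hydroxy-14,15-dinorlabdan-13-one; 4-[(1S,2S,4aR,8aR)-2-hydroxy-2,5,5,8a-tetramethyldecahydronaphthalen-1-yl]butan-2-one | C[C@]1(O)CC[C@@H]2C(C)(C)CCC[C@@]2(C)[C@@H]1CCC(C)=O | intermediate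
5 | 8-O-chlorosulfite ester of 4 | C[C@]1(OS(=O)Cl)CC[C@@H]2C(C)(C)CCC[C@@]2(C)[C@@H]1CCC(C)=O | intermediate
6 | ent-14,15-dinorlabd-8(17)-en-13-one; 4-[(1R,4aR,8aR)-5,5,8a-trimethyl-2-methylidenedecahydronaphthalen-1-yl]butan-2-one | C=C1CC[C@@H]2C(C)(C)CCC[C@@]2(C)[C@@H]1CCC(C)=O | intermediate
7 | triethyl phosphonoacetate | CCOC(=O)CP(=O)(OCC)OCC | starting material
8 | ethyl ent-copalate; ethyl (2E)-3-methyl-5-[(1R,4aR,8aR)-5,5,8a-trimethyl-2-methylidenedecahydronaphthalen-1-yl]pent-2-enoate | C=C1CC[C@@H]2C(C)(C)CCC[C@@]2(C)[C@@H]1CC/C(C)=C/C(=O)OCC | intermediate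
9 | ent-copalol; (2E)-3-methyl-5-[(1R,4aR,8aR)-5,5,8a-trimethyl-2-methylidenedecahydronaphthalen-1-yl]pent-2-en-1-ol | C=C1CC[C@@H]2C(C)(C)CCC[C@@]2(C)[C@@H]1CC/C(C)=C/CO | intermediate
10 | Meldrum's acid (2,2-dimethyl-1,3-dioxane-4,6-dione) | CC1(C)OC(=O)CC(=O)O1 | starting material
11 | ent-copalyl hydrogen malonate (CNP0107438.1) | C=C1CC[C@@H]2C(C)(C)CCC[C@@]2(C)[C@@H]1CC/C(C)=C/COC(=O)CC(=O)O | target

**Totals**
Total step count: 5. Longest linear sequence: 5 (1 → 4 → 6 → 8 → 9 → 11).

**Three steps most likely to fail**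

Step 1 (the proposed new cyclization). Risks are carbonyl binding to the catalyst, early termination, or low enantiomeric ratio. The fallback sets out from 1 and uses known chemistry. Racemic superacid cyclization (FSO3H, 2-nitropropane, −78 °C) gives racemic sclareol oxide F1. Hydrolysis with dilute aqueous HCl in THF gives racemic hydroxy ketone F2. F2 is resolved by preparative chiral SFC on a polysaccharide phase, and the (1S,2S,4aR,8aR) enantiomer is 4, where the route is rejoined.

Step 2 (regiochemistry of the dehydration). Risks are endocyclic Δ7/Δ8 alkenes or re-closure to 3 through the hemiketal form of 4. The fallback sets out from 4 and replaces the E2 pathway by a thermal syn-elimination. The tertiary alcohol is acetylated (AcCl, N,N-dimethylaniline, CH2Cl2, 40 °C) to 8-acetate F3. F3 is then heated (2,4,6-collidine, 170 °C, or flash pyrolysis); ring hydrogens cannot reach the syn-periplanar geometry, so the acetate takes a methyl hydrogen, and the route is rejoined at 6.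

Step 3 (E/Z ratio and sluggish reaction of the methyl ketone). The fallback sets out from 6 and replaces olefination by alkyne carbometalation. Kinetic enolisation and phosphorylation (LDA, ClP(O)(OEt)2, THF, −78 °C) give enol phosphate F4, which is not isolated. More LDA eliminates it to terminal alkyne F5. Zirconium-catalysed carboalumination (Me3Al, Cp2ZrCl2, CH2Cl2), then n-BuLi and paraformaldehyde, gives the E-allylic alcohol with ≥98% E. The route is rejoined at 9, and 8 is bypassed.

**Further compounds**
F1 | step 1 | racemic sclareol oxide (3 and its mirror image, 1:1) | C[C@@]12CCCC(C)(C)[C@H]1CC[C@@]3(C)[C@H]2CC=C(C)O3.C[C@]12CCCC(C)(C)[C@@H]1CC[C@]3(C)[C@@H]2CC=C(C)O3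
F2 | step 1 | racemic 8-hydroxy-14,15-dinorlabdan-13-one (4 and its mirror image, 1:1) | C[C@]1(O)CC[C@@H]2C(C)(C)CCC[C@@]2(C)[C@@H]1CCC(C)=O.C[C@@]1(O)CC[C@H]2C(C)(C)CCC[C@]2(C)[C@H]1CCC(C)=O
F3 | step 2 | 8-acetate of 4; (1S,2S,4aR,8aR)-2,5,5,8a-tetramethyl-1-(3-oxobutyl)decahydronaphthalen-2-yl acetate | C[C@]1(OC(C)=O)CC[C@@H]2C(C)(C)CCC[C@@]2(C)[C@@H]1CCC(C)=O
F4 | step 3 | enol phosphate of 6; diethyl 4-[(1R,4aR,8aR)-5,5,8a-trimethyl-2-methylidenedecahydronaphthalen-1-yl]but-1-en-2-yl phosphate | C=C1CC[C@@H]2C(C)(C)CCC[C@@]2(C)[C@@H]1CCC(=C)OP(=O)(OCC)OCC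
F5 | step 3 | terminal alkyne; (1R,4aR,8aR)-1-(but-3-yn-1-yl)-5,5,8a-trimethyl-2-methylidenedecahydronaphthalene | C=C1CC[C@@H]2C(C)(C)CCC[C@@]2(C)[C@@H]1CCC#C
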